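**Assumption:** the C3=C4 enol geometry in the target string is read as one drawing of a freely equilibrating β-diketone/enol system, and every enedione below is drawn the same way. The fixed stereo-elements are the (E)-C1=C2 alkene and the (S)-carbinol at C7.

## Retrosynthetic overview

1. C7–O is made last: site- and enantioselective benzylic hydroxylation of the 7-deoxy compound 7 (hydride abstraction, p-quinone methide, water addition). This sets the only stereocentre.
2. C1=C2: boron-templated aldol condensation of 6-(4-hydroxyphenyl)hexane-2,4-dione 3 with vanillin 4.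
3. C3–C4: crossed Claisen condensation of raspberry ketone 1 with ethyl acetate 2.
4. No ring is formed: both benzene rings arrive intact in 1 and 4, and no protecting group is used.

## Route

Step 1
Reactants: 1 4-(4-hydroxyphenyl)butan-2-one (raspberry ketone); 2 ethyl acetate
Product: 3 6-(4-hydroxyphenyl)hexane-2,4-dione
Conditions: KOtBu (3.2 equiv), EtOAc (6 equiv), THF, 0 °C → rt; then 1 M HCl to pH 4
Reagents that add atoms: none
Why: Crossed Claisen condensation in which the phenoxide is inert, the ketone enolate is acylated at the methyl carbon, the equilibrium is pulled to the unbranched diketonate (the hindered C3-acyl isomer reverts by retro-Claisen) and any aryl acetate formed at the phenol is cleaved again by alkoxide; no stereocentre is formed.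

Step 2
Reactants: 3 6-(4-hydroxyphenyl)hexane-2,4-dione; 4 vanillin
Product: 7 (E)-1-(4-hydroxy-3-methoxyphenyl)-7-(4-hydroxyphenyl)hept-1-ene-3,5-dione, via dibutoxyboron chelate of the diketone 5 (not isolated), via dibutoxyboron chelate of the styryl diketone 6 (not isolated)
Conditions: B2O3 (0.7 equiv), EtOAc, 75 °C; then 4, B(OBu)3 (2 equiv), n-BuNH2 (0.4 equiv, slow addition), 75 °C; then 0.4 M HCl, 60 °C
Reagents that add atoms: none
Why: Pabon-type boron-templated aldol condensation in which chelation of the 1,3-dicarbonyl unit to boron (5) masks the central carbon, the amine-catalysed condensation with vanillin occurs at the unhindered methyl and not at the C5 methylene (as in dehydrogingerdione syntheses from alkane-2,4-diones), E1cB loss of water gives only the (E)-alkene and dilute acid releases 7 from chelate 6; no stereocentre is formed.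

Step 3
Reactants: 7 (E)-1-(4-hydroxy-3-methoxyphenyl)-7-(4-hydroxyphenyl)hept-1-ene-3,5-dione
Product: 9 (1E,7S)-7-hydroxy-1-(4-hydroxy-3-methoxyphenyl)-7-(4-hydroxyphenyl)hept-1-ene-3,5-dione, via enzyme-bound para-quinone methide 8 (not isolated)
Conditions: (S)-selective VAO-type flavoprotein 4-alkylphenol oxidase variant (1–2 mol%), air, catalase, 50 mM KPi pH 7.5, 10% DMSO, 2 mM 7, 25 °C, dark
Reagents that add atoms: water, O
Why: Proposed new method: flavin-dependent benzylic hydroxylation of a 4-alkylphenol (oxa-1,6-addition of water to an enzyme-bound quinone methide), applied to a diarylheptanoid β-diketone, a substrate class on which it has not been shown; the 4-alkylphenol arm binds as its phenolate, hydride passes from C7–H to N5 of the bound FAD to give the planar p-quinone methide 8, and an active-site water activated by a carboxylate placed on one face only adds to the methide carbon, forming the C7–O bond as the (S)-alcohol while O2 reoxidises the flavin (H2O2 removed by catalase); the feruloyl arm has no sp3 C–H para to its phenol and cannot enter this manifold, so the reaction is site-specific without protection; the closest known reaction is the hydroxylation of 4-ethyl- and 4-propylphenol to 1-(4-hydroxyphenyl)alkanols by vanillyl-alcohol oxidase and p-cresol methylhydroxylase, where the wild-type oxidase gives (R) and the variant with the carboxylate moved to the opposite face (D170S/T457E type) gives (S); the variant needed here must also have an opened channel for the dioxoheptenyl chain and must keep water at C7 so that addition outruns loss of the acidic C6–H.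

## Compound list

1 | 4-(4-hydroxyphenyl)butan-2-one (raspberry ketone) | CC(=O)CCc1ccc(O)cc1 | starting material
2 | ethyl acetate | CCOC(C)=O | starting material
3 | 6-(4-hydroxyphenyl)hexane-2,4-dione (keto–enol mixture, drawn as diketone) | CC(=O)CC(=O)CCc1ccc(O)cc1 | intermediate
4 | vanillin (4-hydroxy-3-methoxybenzaldehyde) | COc1cc(C=O)ccc1O | starting material
5 | dibutoxyboron chelate of 3 (not isolated; simplest defined form of the boron-bound diketone) | CCCCO[B-]1(OCCCC)OC(C)=CC(CCc2ccc(O)cc2)=[O+]1 | intermediate
6 | dibutoxyboron chelate of 7 (not isolated; (E)-styryl alkene) | CCCCO[B-]1(OCCCC)OC(/C=C/c2ccc(O)c(OC)c2)=CC(CCc3ccc(O)cc3)=[O+]1 | intermediate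
7 | (E)-1-(4-hydroxy-3-methoxyphenyl)-7-(4-hydroxyphenyl)hept-1-ene-3,5-dione (drawn as 3-enol) | COc1cc(/C=C/C(O)=C\C(=O)CCc2ccc(O)cc2)ccc1O | intermediate
8 | para-quinone methide of 7, 4-[(6E)-7-(4-hydroxy-3-methoxyphenyl)-3,5-dioxohept-6-en-1-ylidene]cyclohexa-2,5-dien-1-one (enzyme-bound, not isolated) | COc1cc(/C=C/C(O)=C\C(=O)CC=C2C=CC(=O)C=C2)ccc1O | intermediate
9 | (1E,7S)-7-hydroxy-1-(4-hydroxy-3-methoxyphenyl)-7-(4-hydroxyphenyl)hept-1-ene-3,5-dione (drawn as 3-enol) | COc1cc(/C=C/C(O)=C\C(=O)C[C@H](O)c2ccc(O)cc2)ccc1O | target

## Step count and risks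

Total step count: 3. Longest linear sequence: 3 steps (1 → 3 → 7 → 9). The single stereocentre (C7, S) is set in the last step; nothing follows it.

**Step 3 (proposed new step, highest risk).** Four failure modes are expected:
- Quinone methide 8 may lose the acidic C6–H faster than it is hydrated, which gives demethoxycurcumin instead of 9.
- The long substrate may not turn over at all.
- The ee may be insufficient.
- The product may be over-oxidised to the C7 ketone.

The fallback uses known chemistry and forms the C6–C7 bond by an aldol reaction instead. It sets out from vanillin 4 and comes back at 9. Vanillin 4 is condensed with excess acetylacetone under the boron conditions of step 2 to give (E)-6-(4-hydroxy-3-methoxyphenyl)hex-5-ene-2,4-dione (feruloylacetone) F2, the same compound used in the step 2 fallback. F2 is deprotonated three times (LDA 3.2 equiv, THF, −78 °C) and treated with commercial 4-(tert-butyldimethylsilyloxy)benzaldehyde. An AcOH quench at −78 °C gives racemic (E)-7-[4-(tert-butyldimethylsilyloxy)phenyl]-7-hydroxy-1-(4-hydroxy-3-methoxyphenyl)hept-1-ene-3,5-dione F4. Buffered desilylation (TBAF/AcOH, THF, 0 °C) gives racemic 7-hydroxy-1-(4-hydroxy-3-methoxyphenyl)-7-(4-hydroxyphenyl)hept-1-ene-3,5-dione F5. Preparative chiral SFC (amylose carbamate phase) separates the enantiomers, and the (S)-enantiomer is 9.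

**Step 2.** Condensation may also occur at the C5 methylene of 3, or twice, and Pabon yields are often moderate. The fallback changes the disconnection to a C6–C7 alkylation, which has no methyl/methylene choice. It sets out from vanillin 4 and comes back at 7. Vanillin 4 and excess acetylacetone give (E)-6-(4-hydroxy-3-methoxyphenyl)hex-5-ene-2,4-dione (feruloylacetone) F2 by the known boron-mediated mono-condensation. Its trianion (LDA 3.2 equiv, THF, −78 °C) is alkylated at the terminal carbon with commercial 4-(tert-butyldimethylsilyloxy)benzyl bromide (1.0 equiv) to give (E)-7-[4-(tert-butyldimethylsilyloxy)phenyl]-1-(4-hydroxy-3-methoxyphenyl)hept-1-ene-3,5-dione F3. TBAF/AcOH (THF, 0 °C) then gives 7.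

**Step 1.** Ethyl acetate self-condensation, ketone self-aldol, or acylation at C3 may lower the yield. The fallback replaces ester condensation by aldol addition and oxidation. It sets out from 1 and comes back at 3. The kinetic methyl enolate of 1 (LDA 2.1 equiv, THF, −78 °C; the phenoxide is inert) is added to acetaldehyde to give racemic 5-hydroxy-1-(4-hydroxyphenyl)hexan-3-one F1. Titration with Jones reagent (acetone, 0 °C; a para-alkylphenol tolerates this, as in estradiol-to-estrone oxidations) gives 3.

## Further compounds

F1 | step 1 | 5-hydroxy-1-(4-hydroxyphenyl)hexan-3-one (racemic) | CC(O)CC(=O)CCc1ccc(O)cc1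
F2 | step 2 | (E)-6-(4-hydroxy-3-methoxyphenyl)hex-5-ene-2,4-dione (feruloylacetone, drawn as enol) | COc1cc(/C=C/C(O)=C\C(C)=O)ccc1O
F3 | step 2 | (E)-7-[4-(tert-butyldimethylsilyloxy)phenyl]-1-(4-hydroxy-3-methoxyphenyl)hept-1-ene-3,5-dione | COc1cc(/C=C/C(O)=C\C(=O)CCc2ccc(O[Si](C)(C)C(C)(C)C)cc2)ccc1O
F4 | step 3 | (E)-7-[4-(tert-butyldimethylsilyloxy)phenyl]-7-hydroxy-1-(4-hydroxy-3-methoxyphenyl)hept-1-ene-3,5-dione (racemic) | COc1cc(/C=C/C(O)=C\C(=O)CC(O)c2ccc(O[Si](C)(C)C(C)(C)C)cc2)ccc1O
F5 | step 3 | (E)-7-hydroxy-1-(4-hydroxy-3-methoxyphenyl)-7-(4-hydroxyphenyl)hept-1-ene-3,5-dione (racemic) | COc1cc(/C=C/C(O)=C\C(=O)CC(O)c2ccc(O)cc2)ccc1O
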